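A leftover opens the reckoning: in both earlier runs the four readings stop adding up to the charge, and the gap widens late.

| flask | substrate | solid reagent | temperature | remark | time |
|---|---|---|---|---|---|
| violet | 0.20 M | 0.75 equiv | 44 °C | run made earlier |  |
| amber | 0.20 M | 1.1 equiv | 52 °C | run made earlier |  |
| noon | 0.20 M | 1.50 equiv | 40 °C |  | 5.0 min |
| midnight | 0.20 M | 1.50 equiv | 55 °C |  | 5.0 min |

| run | time / min | target / % | substrate / % | intermediate A / % | intermediate C / % |
|---|---|---|---|---|---|
| violet | 1.33 | 1.8 | 66.6 | 24.2 | 6.9 |
| violet | 2.50 | 3.3 | 46.9 | 30.0 | 13.2 |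
| violet | 4.00 | 5.5 | 29.6 | 29.5 | 14.2 |
| violet | 5.00 | 8.6 | 21.8 | 29.6 | 13.0 |
| violet | 6.00 | 8.5 | 14.9 | 30.8 | 11.7 |
| amber | 0.250 | 0 | 82.0 | 17.3 | 0.2 |
| amber | 0.500 | 0 | 68.1 | 26.9 | 4.8 |
| amber | 0.833 | 1.2 | 50.9 | 34.5 | 8.3 |
| amber | 1.50 | 3.7 | 30.6 | 37.1 | 15.5 |
| amber | 3.00 | 10.3 | 8.7 | 23.6 | 15.7 |

(standard deviation of a reading: 0.5 percentage points)

- given per volume of solution although it is solid: solid reagent
- at the start none of the solid reagent is in solution

- which of these there is most of at the end, counted by the substrate in it, noon (target / intermediate A / intermediate C / substrate)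
- which of these there is most of at the end, counted by the substrate in it, midnight (target / intermediate A / intermediate C / substrate)
- the largest of these amounts at the end, in percent of the substrate charged, noon
- the largest of these amounts at the end, in percent of the substrate charged, midnight

At the last amber reading 41.7 % of the charge is unread, beside 10.3 % of target, a ratio of 4.05. Call this the leak ratio, the parts gone unread for each part arriving as target, a selectivity factor read against the target. The last violet reading gives 4.01, but violet differs from amber in both temperature and charge, so this closeness is a reading and proves no constant.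

The rule follows, with the leak ratio held at its reading: target equals the charge, less what is still readable, divided by one plus the leak ratio. Midnight, at 55 °C, differs from amber, read at 52 °C, in charge as well as temperature, and is given amber's value as an assumption, so the rule sets 19.8 % target for a flask emptied of substrate, intermediate A and intermediate C. What stays readable comes off as a correction downward, and this reckoning commits to target leading midnight a little below that figure.

Was one number enough? No: it shares out what has left and carries no clock, so it is silent on noon, where the forecast's substrate figure has to serve.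

The forecast, holding that “an unseen species probably follows C”, names substrate at 39.5 % for noon and target at 36 % for midnight. It agrees with this reckoning on the midnight leader, but its amount stands higher than 19.8 %.

Noon ends with substrate at 39.1 %, and midnight with target at 17.8 %, 18 percentage points below the forecast.

    substrate → intermediate A (k = 0.00313 /s, Ea = 101 kJ/mol)
    partner + intermediate A ⇌ intermediate B (K = 7.50 /M, k = 0.0148 /M/s, Ea = 70.0 kJ/mol, ΔH = −19.0 kJ/mol)
    partner + intermediate A ⇌ intermediate C (K = 241 /M, k = 0.0537 /M/s, Ea = 58.0 kJ/mol, ΔH = −34.0 kJ/mol)
    partner + intermediate C → target (k = 0.0323 /M/s, Ea = 44.0 kJ/mol)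
    partner + intermediate B ⇌ intermediate D (K = 3.11 /M, k = 0.0183 /M/s, Ea = 53.0 kJ/mol, ΔH = 9.00 kJ/mol)
    intermediate C ⇌ intermediate B (k = 0.0273 /s, Ea = 89.0 kJ/mol)
    solid reagent ⇌ partner, rate k7*(cs7 - [partner]) while solid is left; crystals form when [partner] > cs7 (solubility = 0.0870 M, k = 0.187 /s)
    intermediate C → decomposed reagent (k = 0.00573 /s, Ea = 81.0 kJ/mol)
    (constants at 40 °C)

Midnight holds 74.5 % of decomposed reagent at the end. Its readable rest of 7.43 % put into the rule with amber's ratio gives 18.3 % target. Noon at 50.0 min holds 69.1 % of decomposed reagent beside 30.7 % of target, a leak ratio of 2.25.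

The runs stem from a simulated flask from invented constants; scatter was added.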